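**Retrosynthetic overview** (ring A = the formyl-bearing dihydrobenzofuran; ring B = the dihydrobenzofuran carrying the 3,5-dihydroxyphenyl group)
1. Target ⇒ open the C2–O bond of ring A to a free-phenol 2-hydroxyaryl triarylethene; forward, the last step is a chiral-acid ring-closing hydroaryloxylation that sets C2/C3 of ring A.
2. That triarylethene ⇒ Suzuki union of the ring B 4-bromide (as its boronate) with a (Z)-bromoalkene built from 4-acetoxybenzaldehyde (dibromo-olefination) and (5-formyl-2-hydroxyphenyl)boronic acid.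
3. Ring B ⇒ open its C2–O bond to a second triarylethene; forward, the first enantioselective hydroaryloxylation sets C2/C3 of ring B, then the methyl ethers are removed.
4. That triarylethene ⇒ 2-hydroxybenzophenone + 4-methoxybenzyl Grignard; benzophenone ⇒ Friedel–Crafts acylation of 1-bromo-3,5-dimethoxybenzene.
5. Ring order: ring B first, ring A last; both heterocycles are closed by C–O bond formation.

Assumption: (4-methoxybenzyl)magnesium chloride solution and (5-formyl-2-hydroxyphenyl)boronic acid are bought as catalogue items, and the IDPi enantiomer that gives the (2R,3R) series is fixed in a first small-scale run.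

**Step 1**
Reactants: 1 1-bromo-3,5-dimethoxybenzene; 2 3,5-dimethoxybenzoyl chloride
Product: 4 (2-bromo-6-hydroxy-4-methoxyphenyl)(3,5-dimethoxyphenyl)methanone, via tetramethoxy ketone 3 (not isolated)
Conditions: AlCl3 (2.5 equiv), CH2Cl2, 0 → 40 °C; aq. HCl work-up
Reagents that add atoms: none
Why: Friedel–Crafts acylation goes ortho to bromine and para to a methoxy group (the site between the two methoxy groups is more hindered, as in the Vilsmeier formylation of 1), and the aluminium chelate of the ketone then cleaves only the methyl ether ortho to the carbonyl, freeing exactly the phenol that becomes the ring B oxygen.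

**Step 2**
Reactants: 4 (2-bromo-6-hydroxy-4-methoxyphenyl)(3,5-dimethoxyphenyl)methanone; 5 (4-methoxybenzyl)magnesium chloride
Product: 7 3-bromo-2-[1-(3,5-dimethoxyphenyl)-2-(4-methoxyphenyl)ethenyl]-5-methoxyphenol (E/Z mixture), via tertiary carbinol 6 (not isolated)
Conditions: 5 (3.5 equiv), LaCl3·2LiCl (1 equiv), THF, 0 °C → rt; 1 M aq. HCl quench, 0 °C; then PPTS (10 mol%), toluene, 60 °C
Reagents that add atoms: none
Why: Grignard 1,2-addition to the phenoxide-chelated hindered ketone (lanthanum salt assisted) followed by mild E1 dehydration through the ortho/para-oxygen-stabilised tertiary benzylic cation; no stereocentre is formed and the alkene geometry does not matter because both isomers converge in step 3.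

**Step 3**
Reactants: 7 3-bromo-2-[1-(3,5-dimethoxyphenyl)-2-(4-methoxyphenyl)ethenyl]-5-methoxyphenol (E/Z mixture)
Product: 8 (2R,3R)-4-bromo-3-(3,5-dimethoxyphenyl)-6-methoxy-2-(4-methoxyphenyl)-2,3-dihydro-1-benzofuran
Conditions: IDPi (imidodiphosphorimidate from two homochiral 3,3'-bis[3,5-bis(trifluoromethyl)phenyl]-BINOL units, inner N-triflyl groups; 5 mol%, enantiomer giving (2R,3R)-8), CHCl3, −20 °C, 0.02 M, stopped at full conversion; recrystallisation
Reagents that add atoms: none
Why: Proposed new method: a chiral-Brønsted-acid-catalysed enantioselective intramolecular hydroaryloxylation of a 2-(1,2-diarylvinyl)phenol, in which the confined acid protonates the alkene carbon bearing the two aryl groups (this creates C3, the face being chosen inside the chiral anion pocket while the anion is hydrogen-bonded to the ortho phenol) and the phenol then closes the C2–O bond on the resulting 4-methoxybenzylic cation anti to the C3 aryl group (this creates C2, trans), the E and Z alkenes interconverting under the acid by reversible protonation at the other alkene carbon so that both feed the same ion pair; closest known reaction type: IDPi-catalysed asymmetric intramolecular hydroalkoxylation of alkenes and the achiral acid cyclisation of 2-hydroxystilbenes to 2-aryl-2,3-dihydrobenzofurans.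

**Step 4**
Reactants: 8 (2R,3R)-4-bromo-3-(3,5-dimethoxyphenyl)-6-methoxy-2-(4-methoxyphenyl)-2,3-dihydro-1-benzofuran
Product: 9 (2R,3R)-4-bromo-3-(3,5-dihydroxyphenyl)-2-(4-hydroxyphenyl)-2,3-dihydro-1-benzofuran-6-ol
Conditions: BBr3 (8 equiv), CH2Cl2, −78 → 0 °C; then MeOH, aq. NaHCO3
Reagents that add atoms: none
Why: BBr3 cleavage of the four aryl methyl ethers (Lewis-acid demethylation) at the one stage where it is harmless, since no alkene and no ring A are present, C3 has no epimerisation pathway and any reversible opening at C2 through the benzylic cation re-closes to the favoured trans ring, so (2R,3R) is retained.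

**Step 5**
Reactants: 10 4-formylphenyl acetate
Product: 11 4-(2,2-dibromoethenyl)phenyl acetate
Conditions: CBr4 (2 equiv), PPh3 (4 equiv), CH2Cl2, 0 °C
Reagents that add atoms: carbon tetrabromide, BrC(Br)(Br)Br
Why: Ramirez dibromo-olefination (first stage of the Corey–Fuchs reaction) of an aryl aldehyde through the ylide Ph3P=CBr2, which tolerates the aryl acetate.

**Step 6**
Reactants: 11 4-(2,2-dibromoethenyl)phenyl acetate; 12 (5-formyl-2-hydroxyphenyl)boronic acid
Product: 14 3-[(Z)-1-bromo-2-(4-hydroxyphenyl)ethenyl]-4-hydroxybenzaldehyde, via acetate bromoalkene 13 (not isolated)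
Conditions: Pd2(dba)3 (2.5 mol%), tris(2-furyl)phosphine (15 mol%), 2 M aq. Na2CO3, 1,4-dioxane, 65 °C; then K2CO3, MeOH, rt
Reagents that add atoms: none
Why: Suzuki–Miyaura mono-coupling of a 1,1-dibromoalkene, in which zerovalent palladium inserts selectively into the less hindered C–Br bond trans to the aryl group and so gives only the (Z)-bromoalkene, followed by methanolysis of the phenyl acetate.

**Step 7**
Reactants: 9 (2R,3R)-4-bromo-3-(3,5-dihydroxyphenyl)-2-(4-hydroxyphenyl)-2,3-dihydro-1-benzofuran-6-ol; 14 3-[(Z)-1-bromo-2-(4-hydroxyphenyl)ethenyl]-4-hydroxybenzaldehyde; 15 bis(pinacolato)diboron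
Product: 17 3-[(E)-1-[(2R,3R)-3-(3,5-dihydroxyphenyl)-6-hydroxy-2-(4-hydroxyphenyl)-2,3-dihydro-1-benzofuran-4-yl]-2-(4-hydroxyphenyl)ethenyl]-4-hydroxybenzaldehyde, via aryl boronate 16 (not isolated)
Conditions: 9, 15, Pd(OAc)2 (5 mol%), SPhos (10 mol%), KOAc (3 equiv), 1,4-dioxane, 90 °C; then 14, 2 M aq. K2CO3, THF, 55 °C; work-up at pH 6, reversed-phase chromatography without acid modifier
Reagents that add atoms: none
Why: One-pot Miyaura borylation/Suzuki–Miyaura coupling, in which the hindered aryl bromide is borylated under weakly basic KOAc conditions and the boronate is joined to the alkenyl bromide with retention of alkene geometry under mild carbonate base, conditions that free phenols, the aldehyde and the 2-(4-hydroxyphenyl)dihydrobenzofuran tolerate (as in routine K2CO3 methylations of oligostilbenes) and that touch no stereocentre.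

**Step 8**
Reactants: 17 3-[(E)-1-[(2R,3R)-3-(3,5-dihydroxyphenyl)-6-hydroxy-2-(4-hydroxyphenyl)-2,3-dihydro-1-benzofuran-4-yl]-2-(4-hydroxyphenyl)ethenyl]-4-hydroxybenzaldehyde
Product: 18 (2R,3R)-3-[(2R,3R)-3-(3,5-dihydroxyphenyl)-6-hydroxy-2-(4-hydroxyphenyl)-2,3-dihydro-1-benzofuran-4-yl]-2-(4-hydroxyphenyl)-2,3-dihydro-1-benzofuran-5-carbaldehyde (CNP0318276.1)
Conditions: the same IDPi (5 mol%, the enantiomer that delivers the (2R,3R) ring A), EtOAc/CH2Cl2 1:3, −40 → −20 °C, 0.01 M; Et3N quench at full conversion; reversed-phase HPLC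
Reagents that add atoms: none
Why: Proposed new method: second use of the step 3 hydroaryloxylation, now on a free 4-hydroxystilbene-type alkene, where the chiral acid tautomerises the alkene to a neutral p-quinone methide by catalyst-controlled protonation at C3 (3R; the phenol-bearing aryl, the second aryl and C2 are arranged as in step 3, so the same catalyst enantiomer should be matched) and the formyl-bearing phenol adds 5-exo to the quinone methide carbon to close the C2–O bond trans (2R), the five-membered O-closure outrunning attack by the neighbouring resorcinol carbon; closest known reaction type: chiral phosphoric acid catalysis of additions to in situ formed p-quinone methides, the facile acid-mediated E/Z isomerisation of 4-hydroxytriarylethylenes through the same tautomer, and the biosynthetic quinone methide ring closure of oligostilbenes.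

**Compound list**
1 | 1-bromo-3,5-dimethoxybenzene | COc1cc(Br)cc(OC)c1 | starting material
2 | 3,5-dimethoxybenzoyl chloride | COc1cc(cc(OC)c1)C(Cl)=O | starting material
3 | (2-bromo-4,6-dimethoxyphenyl)(3,5-dimethoxyphenyl)methanone | COc1cc(OC)c(C(=O)c2cc(OC)cc(OC)c2)c(Br)c1 | intermediate
4 | (2-bromo-6-hydroxy-4-methoxyphenyl)(3,5-dimethoxyphenyl)methanone | COc1cc(O)c(C(=O)c2cc(OC)cc(OC)c2)c(Br)c1 | intermediate
5 | (4-methoxybenzyl)magnesium chloride | COc1ccc(C[Mg]Cl)cc1 | starting material
6 | rac-1-(2-bromo-6-hydroxy-4-methoxyphenyl)-1-(3,5-dimethoxyphenyl)-2-(4-methoxyphenyl)ethan-1-ol | COc1ccc(CC(O)(c2cc(OC)cc(OC)c2)c2c(O)cc(OC)cc2Br)cc1 | intermediate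
7 | 3-bromo-2-[1-(3,5-dimethoxyphenyl)-2-(4-methoxyphenyl)ethenyl]-5-methoxyphenol (E/Z mixture) | COc1ccc(C=C(c2cc(OC)cc(OC)c2)c2c(O)cc(OC)cc2Br)cc1 | intermediate
8 | (2R,3R)-4-bromo-3-(3,5-dimethoxyphenyl)-6-methoxy-2-(4-methoxyphenyl)-2,3-dihydro-1-benzofuran | Brc1cc(OC)cc2c1[C@@H](c1cc(OC)cc(OC)c1)[C@H](c1ccc(OC)cc1)O2 | intermediate
9 | (2R,3R)-4-bromo-3-(3,5-dihydroxyphenyl)-2-(4-hydroxyphenyl)-2,3-dihydro-1-benzofuran-6-ol | Brc1cc(O)cc2c1[C@@H](c1cc(O)cc(O)c1)[C@H](c1ccc(O)cc1)O2 | intermediate
10 | 4-formylphenyl acetate | CC(=O)Oc1ccc(C=O)cc1 | starting material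
11 | 4-(2,2-dibromoethenyl)phenyl acetate | CC(=O)Oc1ccc(C=C(Br)Br)cc1 | intermediate
12 | (5-formyl-2-hydroxyphenyl)boronic acid | OB(O)c1cc(C=O)ccc1O | starting material
13 | 4-[(Z)-2-bromo-2-(5-formyl-2-hydroxyphenyl)ethenyl]phenyl acetate | CC(=O)Oc1ccc(/C=C(\Br)c2cc(C=O)ccc2O)cc1 | intermediate
14 | 3-[(Z)-1-bromo-2-(4-hydroxyphenyl)ethenyl]-4-hydroxybenzaldehyde | Oc1ccc(/C=C(\Br)c2cc(C=O)ccc2O)cc1 | intermediate
15 | bis(pinacolato)diboron | CC1(C)OB(OC1(C)C)B1OC(C)(C)C(C)(C)O1 | starting material
16 | (2R,3R)-3-(3,5-dihydroxyphenyl)-2-(4-hydroxyphenyl)-4-(4,4,5,5-tetramethyl-1,3,2-dioxaborolan-2-yl)-2,3-dihydro-1-benzofuran-6-ol | CC1(C)OB(OC1(C)C)c1cc(O)cc2c1[C@@H](c1cc(O)cc(O)c1)[C@H](c1ccc(O)cc1)O2 | intermediate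
17 | 3-[(E)-1-[(2R,3R)-3-(3,5-dihydroxyphenyl)-6-hydroxy-2-(4-hydroxyphenyl)-2,3-dihydro-1-benzofuran-4-yl]-2-(4-hydroxyphenyl)ethenyl]-4-hydroxybenzaldehyde | O=Cc1ccc(O)c(c1)/C(=C/c1ccc(O)cc1)c1cc(O)cc2c1[C@@H](c1cc(O)cc(O)c1)[C@H](c1ccc(O)cc1)O2 | intermediate
18 | (2R,3R)-3-[(2R,3R)-3-(3,5-dihydroxyphenyl)-6-hydroxy-2-(4-hydroxyphenyl)-2,3-dihydro-1-benzofuran-4-yl]-2-(4-hydroxyphenyl)-2,3-dihydro-1-benzofuran-5-carbaldehyde | O=Cc1ccc2c(c1)[C@@H](c1cc(O)cc3c1[C@@H](c1cc(O)cc(O)c1)[C@H](c1ccc(O)cc1)O3)[C@H](c1ccc(O)cc1)O2 | target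

**Totals**
Total step count: 8. Longest linear sequence: 6 (steps 1, 2, 3, 4, 7, 8).

**Three steps most likely to fail**

Step 3, the new enantioselective ring closure: the ee may be low, or achiral background cyclisation of 7 may compete. The fallback uses known chemistry, sets out from 4 and comes back at 8. O-Alkylation of 4 with 4-methoxybenzyl chloride (K2CO3, DMF) gives the 4-methoxybenzyl ether F1. Condensation with hydrazine hydrate (cat. AcOH, n-BuOH, 110 °C) gives the hydrazone F2. MnO2 oxidation gives the diaryldiazomethane F3, which is not isolated. F3 undergoes the established enantioselective intramolecular C–H insertion of a donor/donor rhodium carbene into the benzylic ether C–H bond with Rh2(R-PTAD)4 (or its mirror image, as a screen dictates), giving the cis-dihydrobenzofuran F4 with C3 set by the catalyst. Brief treatment with TFA epimerises C2 through the 4-methoxybenzylic cation to the trans isomer 8.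

Step 7, the one-pot borylation and coupling of two hindered, polyphenolic partners. The fallback reverses the order in which the two aryl groups are put on the dibromo-olefin; it sets out from 9 and 11 and comes back at 18. Boronate 16 is made from 9 as before but is coupled first with 11 at its unhindered trans C–Br bond (Pd2(dba)3, tris(2-furyl)phosphine, aq. Na2CO3, 60 °C), giving the acetate bromoalkene F5. K2CO3/MeOH converts F5 into the phenol bromoalkene F6. The second Suzuki coupling, now with the small boronic acid 12 (Pd(OAc)2, SPhos, aq. K2CO3, 55 °C), gives the Z isomer of 17, F7. Step 8 applied to F7 gives 18, because both alkene isomers pass through the same quinone methide.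

Step 8, the second use of the new ring closure: catalyst control over C3 next to the existing ring B centres is untested, and acid-triggered opening of either ring must be avoided. The fallback uses known chemistry, sets out from 17 and comes back at 18. Catalyst control is given up and 17 is cyclised under substrate control with an achiral acid, the way quinone methide precursors are closed in oligostilbene chemistry (HCO2H, or 1 mol% TsOH·H2O in MeCN, 0 °C). Ring closure is still trans, so only two products form: 18 and its ring A (2S,3S) diastereomer F8. They are separated by reversed-phase HPLC.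

**Further compounds**
F1 | step 3 | (2-bromo-4-methoxy-6-[(4-methoxyphenyl)methoxy]phenyl)(3,5-dimethoxyphenyl)methanone | COc1ccc(COc2cc(OC)cc(Br)c2C(=O)c2cc(OC)cc(OC)c2)cc1
F2 | step 3 | (2-bromo-4-methoxy-6-[(4-methoxyphenyl)methoxy]phenyl)(3,5-dimethoxyphenyl)methanone hydrazone | COc1ccc(COc2cc(OC)cc(Br)c2C(=NN)c2cc(OC)cc(OC)c2)cc1
F3 | step 3 | 1-bromo-2-[diazo(3,5-dimethoxyphenyl)methyl]-5-methoxy-3-[(4-methoxyphenyl)methoxy]benzene | COc1ccc(COc2cc(OC)cc(Br)c2C(=[N+]=[N-])c2cc(OC)cc(OC)c2)cc1
F4 | step 3 | (2S,3R)-4-bromo-3-(3,5-dimethoxyphenyl)-6-methoxy-2-(4-methoxyphenyl)-2,3-dihydro-1-benzofuran (cis) | Brc1cc(OC)cc2c1[C@@H](c1cc(OC)cc(OC)c1)[C@@H](c1ccc(OC)cc1)O2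
F5 | step 7 | 4-[(Z)-2-bromo-2-[(2R,3R)-3-(3,5-dihydroxyphenyl)-6-hydroxy-2-(4-hydroxyphenyl)-2,3-dihydro-1-benzofuran-4-yl]ethenyl]phenyl acetate | CC(=O)Oc1ccc(/C=C(\Br)c2cc(O)cc3c2[C@@H](c2cc(O)cc(O)c2)[C@H](c2ccc(O)cc2)O3)cc1
F6 | step 7 | (2R,3R)-4-[(Z)-1-bromo-2-(4-hydroxyphenyl)ethenyl]-3-(3,5-dihydroxyphenyl)-2-(4-hydroxyphenyl)-2,3-dihydro-1-benzofuran-6-ol | Oc1ccc(/C=C(\Br)c2cc(O)cc3c2[C@@H](c2cc(O)cc(O)c2)[C@H](c2ccc(O)cc2)O3)cc1
F7 | step 7 | 3-[(Z)-1-[(2R,3R)-3-(3,5-dihydroxyphenyl)-6-hydroxy-2-(4-hydroxyphenyl)-2,3-dihydro-1-benzofuran-4-yl]-2-(4-hydroxyphenyl)ethenyl]-4-hydroxybenzaldehyde | O=Cc1ccc(O)c(c1)/C(=C\c1ccc(O)cc1)c1cc(O)cc2c1[C@@H](c1cc(O)cc(O)c1)[C@H](c1ccc(O)cc1)O2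
F8 | step 8 | (2S,3S)-3-[(2R,3R)-3-(3,5-dihydroxyphenyl)-6-hydroxy-2-(4-hydroxyphenyl)-2,3-dihydro-1-benzofuran-4-yl]-2-(4-hydroxyphenyl)-2,3-dihydro-1-benzofuran-5-carbaldehyde | O=Cc1ccc2c(c1)[C@H](c1cc(O)cc3c1[C@@H](c1cc(O)cc(O)c1)[C@H](c1ccc(O)cc1)O3)[C@@H](c1ccc(O)cc1)O2
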